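## Retrosynthetic overview

1. Locants used throughout: C1=C2(Me)–C3(O)–C4–C5–C6(Me,OH)–C7(Br)–C8–C9–C10(ring CH)–C11(Me)=C12–C13–C14(Me)=C15–C16H2–Ar. The 15-membered lactone is the last ring, closed by Pd-catalysed carbonylative macrolactonisation of an aryl bromide onto the C3 alcohol.
2. C11–Me comes from the enol triflate of a 2,3-disubstituted cyclohex-3-enone. That six-membered ring is made by one-carbon ring expansion (1,2-alkenyl shift, C10 inserted between C11 and C15) of a 2-benzyl-3-methylcyclopentenone with the chain diazoalkane; this step joins the two halves and sets C10.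
3. Cyclopentenone half: Negishi benzylation of 2-bromo-3-methylcyclopent-2-enone with a benzylzinc made in three steps from o-cresol.
4. Chain half: asymmetric Nozaki–Hiyama–Kishi isopropenylation of pent-4-ynal (C3), carboalumination/allylation (E-C6=C7), Shi epoxidation and bromide opening (C6, C7), anti-Markovnikov oxidation to the C10 aldehyde.
5. Ring order: arene (bought) → cyclopentenone (bought) → cyclohexenone by ring expansion → cyclohexa-1,4-diene → macrolactone.

Assumption: pent-4-ynal and 2-bromo-3-methylcyclopent-2-en-1-one are taken as catalogue compounds, and the antipode of the chiral ligand in steps 5 and 12 is chosen by experiment to give the configurations shown.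

## Route

Step 1
Reactants: 1 2-methylphenol (o-cresol)
Product: 2 4-bromo-2-methylphenol
Conditions: NBS (1.0 equiv), MeCN, 0 °C
Reagents that add atoms: N-bromosuccinimide, O=C1CCC(=O)N1Br
Why: Electrophilic aromatic bromination in which the hydroxyl group directs para (the open ortho position is the minor site); no stereocentre is formed.

Step 2
Reactants: 2 4-bromo-2-methylphenol
Product: 3 (4-bromo-2-methylphenoxy)(tert-butyl)dimethylsilane
Conditions: TBSCl, imidazole, DMF, rt
Reagents that add atoms: tert-butyldimethylsilyl chloride, CC(C)(C)[Si](C)(C)Cl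
Why: Standard phenol silylation; the aryl silyl ether tolerates the radical, organozinc, Lewis-acid, amide-base and mild-acid steps that follow and is removed by fluoride at the end.

Step 3
Reactants: 3 (4-bromo-2-methylphenoxy)(tert-butyl)dimethylsilane
Product: 4 [4-bromo-2-(bromomethyl)phenoxy](tert-butyl)dimethylsilane
Conditions: NBS (1.05 equiv), AIBN (cat.), PhCF3, 85 °C
Reagents that add atoms: N-bromosuccinimide, O=C1CCC(=O)N1Br
Why: Wohl–Ziegler radical bromination; radical-chain conditions in a non-polar solvent favour the single benzylic position over the ring.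

Step 4
Reactants: 4 [4-bromo-2-(bromomethyl)phenoxy](tert-butyl)dimethylsilane; 5 2-bromo-3-methylcyclopent-2-en-1-one
Product: 7 2-{[5-bromo-2-(tert-butyldimethylsilyloxy)phenyl]methyl}-3-methylcyclopent-2-en-1-one, via benzylzinc bromide 6 (not isolated)
Conditions: Zn dust, LiCl, THF, rt; then 5, Pd(OAc)2 (2 mol %), SPhos (4 mol %), THF, rt
Reagents that add atoms: zinc, [Zn] (held in 6 only)
Why: Negishi sp3–sp2 coupling; zinc inserts only into the benzylic C–Br bond, and zerovalent palladium adds to the activated α-bromoenone much faster than to the electron-rich aryl bromide.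

Step 5
Reactants: 8 pent-4-ynal; 9 2-bromopropene
Product: 10 triethyl{[(3S)-2-methylhept-1-en-6-yn-3-yl]oxy}silane
Conditions: CrCl2 (10 mol %), chiral oxazoline–sulfonamide ligand (Kishi type, 11 mol %), NiCl2 (2 mol %), Mn powder, Et3SiCl, LiCl, MeCN, rt
Reagents that add atoms: chlorotriethylsilane, CC[Si](Cl)(CC)CC
Why: Catalytic asymmetric Nozaki–Hiyama–Kishi alkenylation; the ligated chromium delivers the isopropenyl group to one aldehyde face to set C3 (S), and Et3SiCl turns the catalyst over while capping the alkoxide as the TES ether.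

Step 6
Reactants: 10 triethyl{[(3S)-2-methylhept-1-en-6-yn-3-yl]oxy}silane; 11 allyl bromide
Product: 13 triethyl{[(3S,6E)-2,6-dimethyldeca-1,6,9-trien-3-yl]oxy}silane, via alkenyldimethylalane 12 (not isolated)
Conditions: AlMe3 (2.5 equiv), Cp2ZrCl2 (25 mol %), CH2Cl2, 0 °C to rt; then 11, Pd(PPh3)4 (3 mol %), THF, rt
Reagents that add atoms: trimethylaluminium, C[Al](C)C
Why: Negishi zirconium-catalysed syn-carboalumination puts methyl on C6 and aluminium on C7, and the palladium-catalysed allylation proceeds with retention to give the E-trisubstituted alkene carrying C8–C10.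

Step 7
Reactants: 13 triethyl{[(3S,6E)-2,6-dimethyldeca-1,6,9-trien-3-yl]oxy}silane
Product: 14 triethyl{[(3S)-2-methyl-5-[(2S,3S)-2-methyl-3-(prop-2-en-1-yl)oxiran-2-yl]pent-1-en-3-yl]oxy}silane
Conditions: ent-Shi ketone (L-fructose-derived, 30 mol %), KHSO5 (as 2KHSO5·KHSO4·K2SO4), K2CO3, Bu4NHSO4, aqueous Na2B4O7 buffer, MeCN/CH2(OMe)2, 0 °C
Reagents that add atoms: potassium peroxymonosulfate, [K+].[O-]S(=O)(=O)OO
Why: Shi asymmetric epoxidation; the chiral dioxirane reacts only with the electron-rich trisubstituted alkene (terminal and 1,1-disubstituted alkenes are much slower) through the spiro transition state to give the (6S,7S)-epoxide.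

Step 8
Reactants: 14 triethyl{[(3S)-2-methyl-5-[(2S,3S)-2-methyl-3-(prop-2-en-1-yl)oxiran-2-yl]pent-1-en-3-yl]oxy}silane
Product: 15 (3S,6S,7R)-7-bromo-2,6-dimethyl-3-(triethylsilyloxy)deca-1,9-dien-6-ol
Conditions: Li2NiBr4 (THF solution), THF, 0 °C to rt; pH 7 phosphate buffer work-up
Reagents that add atoms: dilithium tetrabromonickelate, [Li+].[Li+].[Ni+2].[Br-].[Br-].[Br-].[Br-]
Why: SN2 epoxide opening by soft bromide at the less substituted carbon C7 with inversion (7S to 7R), leaving the C6–O bond and its configuration untouched, which gives the anti bromohydrin.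

Step 9
Reactants: 15 (3S,6S,7R)-7-bromo-2,6-dimethyl-3-(triethylsilyloxy)deca-1,9-dien-6-ol
Product: 16 (3S,6S,7R)-7-bromo-2,6-dimethyl-3,6-bis(triethylsilyloxy)deca-1,9-diene
Conditions: Et3SiOTf, 2,6-lutidine, CH2Cl2, −78 to 0 °C
Reagents that add atoms: triethylsilyl triflate, CC[Si](CC)(CC)OS(=O)(=O)C(F)(F)F
Why: Silyl triflate silylation of the tertiary alcohol, which blocks re-closure to the epoxide under the basic steps ahead.

Step 10
Reactants: 16 (3S,6S,7R)-7-bromo-2,6-dimethyl-3,6-bis(triethylsilyloxy)deca-1,9-diene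
Product: 18 (4R,5S,8S)-4-bromo-5,9-dimethyl-5,8-bis(triethylsilyloxy)dec-9-enal, via alkyldisiamylborane 17 (not isolated)
Conditions: Sia2BH (from BH3·SMe2 and 2-methylbut-2-ene), THF, 0 °C; then NMO (8 equiv), (n-Pr4N)RuO4 (5 mol %), 4 Å sieves, CH2Cl2, rt
Reagents that add atoms: N-methylmorpholine N-oxide, C[N+]1([O-])CCOCC1; disiamylborane, CC(C)C(C)BC(C)C(C)C (held in 17 only)
Why: Anti-Markovnikov hydroboration by the bulky dialkylborane selects the monosubstituted alkene over the hindered 1,1-disubstituted one, and amine-oxide oxidation of the C–B bond followed by perruthenate oxidation gives the aldehyde in the same flask.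

Step 11
Reactants: 18 (4R,5S,8S)-4-bromo-5,9-dimethyl-5,8-bis(triethylsilyloxy)dec-9-enal
Product: 19 [(4R,5S,8S)-4-bromo-5,9-dimethyl-5,8-bis(triethylsilyloxy)dec-9-en-1-ylidene]hydrazine
Conditions: N2H4 (anhydrous, 10 equiv), EtOH, 0 °C, inverse addition; used crude
Reagents that add atoms: hydrazine, NN
Why: Hydrazone condensation; the large excess of hydrazine suppresses azine formation and the hindered secondary bromide is not displaced at 0 °C.

Step 12
Reactants: 19 [(4R,5S,8S)-4-bromo-5,9-dimethyl-5,8-bis(triethylsilyloxy)dec-9-en-1-ylidene]hydrazine; 7 2-{[5-bromo-2-(tert-butyldimethylsilyloxy)phenyl]methyl}-3-methylcyclopent-2-en-1-one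
Product: 21 (2R)-2-[(3R,4S,7S)-3-bromo-4,8-dimethyl-4,7-bis(triethylsilyloxy)non-8-en-1-yl]-3-{[5-bromo-2-(tert-butyldimethylsilyloxy)phenyl]methyl}-4-methylcyclohex-3-en-1-one, via diazoalkane 20 (not isolated)
Conditions: activated MnO2, CH2Cl2, −30 °C, cold filtration; filtrate added to 7 (1.2 equiv), Sc(OTf)3 (10 mol %), indane-fused tris(oxazoline) ligand (12 mol %), toluene, −78 °C
Reagents that add atoms: none
Why: Proposed new method: the chiral scandium Lewis acid binds the enone carbonyl and the unstabilised diazo carbon (C10) adds 1,2 (the tetrasubstituted C=C is too hindered for pyrazoline formation); the β-oxido diazonium then collapses by anti-periplanar 1,2-shift of the electron-rich alkenyl carbon C15 (better migrating group than the CH2, bridged cyclopropylcarbinyl-like transition state) with loss of N2, so C10 is inserted between C11 and C15 and the five-membered ring becomes the six-membered one; the ligand fixes which enantioface of the diazo carbon attacks and the shift inverts that carbon stereospecifically, giving (R)-C10 (the S centre of the target after a CIP priority change), with the C10 epimer a separable diastereomer; closest known reaction type: Sc(OTf)3-catalysed enantioselective diazoalkane ring expansion of saturated cycloalkanones (Tiffeneau–Demjanov-type homologation), not shown for cyclopentenones with alkenyl migration or for functionalised unstabilised diazoalkanes.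

Step 13
Reactants: 21 (2R)-2-[(3R,4S,7S)-3-bromo-4,8-dimethyl-4,7-bis(triethylsilyloxy)non-8-en-1-yl]-3-{[5-bromo-2-(tert-butyldimethylsilyloxy)phenyl]methyl}-4-methylcyclohex-3-en-1-one
Product: 22 (6R)-6-[(3R,4S,7S)-3-bromo-4,8-dimethyl-4,7-bis(triethylsilyloxy)non-8-en-1-yl]-5-{[5-bromo-2-(tert-butyldimethylsilyloxy)phenyl]methyl}-4-methylcyclohexa-1,4-dien-1-yl trifluoromethanesulfonate
Conditions: KN(SiMe3)2 (1.1 equiv), THF, −78 °C; then PhNTf2, −78 to −40 °C
Reagents that add atoms: N-phenylbis(trifluoromethanesulfonimide), O=S(=O)(N(c1ccccc1)S(=O)(=O)C(F)(F)F)C(F)(F)F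
Why: Kinetic enolisation by the bulky amide at the unhindered C12 methylene and O-triflation; A(1,2) strain with the C15 benzyl group holds the C10 side chain pseudoaxial, so the C10–H lies near the carbonyl plane, is not removed, and C10 keeps its configuration.

Step 14
Reactants: 22 (6R)-6-[(3R,4S,7S)-3-bromo-4,8-dimethyl-4,7-bis(triethylsilyloxy)non-8-en-1-yl]-5-{[5-bromo-2-(tert-butyldimethylsilyloxy)phenyl]methyl}-4-methylcyclohexa-1,4-dien-1-yl trifluoromethanesulfonate
Product: 23 tert-butyl(4-bromo-2-{[(6S)-6-[(3R,4S,7S)-3-bromo-4,8-dimethyl-4,7-bis(triethylsilyloxy)non-8-en-1-yl]-2,5-dimethylcyclohexa-1,4-dien-1-yl]methyl}phenoxy)dimethylsilane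
Conditions: MeZnCl (THF solution, 3 equiv), Pd(PPh3)4 (5 mol %), THF, 0 °C to rt
Reagents that add atoms: methylzinc chloride, C[Zn]Cl
Why: Negishi coupling of the enol triflate; zerovalent palladium inserts into the vinyl C–OTf bond at room temperature well before the electron-rich aryl bromide or the secondary alkyl bromide, and C10 is untouched (its label becomes S by priority change only).

Step 15
Reactants: 23 tert-butyl(4-bromo-2-{[(6S)-6-[(3R,4S,7S)-3-bromo-4,8-dimethyl-4,7-bis(triethylsilyloxy)non-8-en-1-yl]-2,5-dimethylcyclohexa-1,4-dien-1-yl]methyl}phenoxy)dimethylsilane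
Product: 24 (3S,6S,7R)-7-bromo-9-[(1S)-2-{[5-bromo-2-(tert-butyldimethylsilyloxy)phenyl]methyl}-3,6-dimethylcyclohexa-2,5-dien-1-yl]-2,6-dimethyl-6-(triethylsilyloxy)non-1-en-3-ol
Conditions: PPTS (0.2 equiv), MeOH/CH2Cl2 1:1, 0 °C
Reagents that add atoms: none
Why: Acid-catalysed methanolysis; the secondary triethylsilyl ether is cleaved much faster than the hindered tertiary one, and the aryl silyl ether is acid-stable.

Step 16
Reactants: 24 (3S,6S,7R)-7-bromo-9-[(1S)-2-{[5-bromo-2-(tert-butyldimethylsilyloxy)phenyl]methyl}-3,6-dimethylcyclohexa-2,5-dien-1-yl]-2,6-dimethyl-6-(triethylsilyloxy)non-1-en-3-ol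
Product: 25 (3S,6S,7R,10S)-macrolactone bis-silyl ether (26 with the phenol as tert-butyldimethylsilyl ether and the C6 hydroxyl as triethylsilyl ether)
Conditions: Pd(OAc)2 (10 mol %), Xantphos (12 mol %), CO (1 atm), Et3N, toluene, 85 °C, syringe-pump addition to 1 mM
Reagents that add atoms: carbon monoxide, [C-]#[O+]
Why: Palladium-catalysed alkoxycarbonylation run as a macrolactonisation; oxidative addition to the aryl bromide, CO insertion and capture of the acyl-palladium by the C3 hydroxyl at high dilution close the 15-membered ring without touching the C3 stereocentre.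

Step 17
Reactants: 25 (3S,6S,7R,10S)-macrolactone bis-silyl ether
Product: 26 CNP0186361.2 (target)
Conditions: HF·pyridine, pyridine, THF, 0 °C to rt
Reagents that add atoms: none
Why: Fluoride desilylation of the tertiary triethylsilyl ether and the aryl silyl ether under non-basic conditions, so the bromohydrin does not close to the epoxide and the lactone and skipped diene survive.

## Compound list

1 | 2-methylphenol (o-cresol) | Cc1ccccc1O | starting material
2 | 4-bromo-2-methylphenol | Cc1cc(Br)ccc1O | intermediate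
3 | (4-bromo-2-methylphenoxy)(tert-butyl)dimethylsilane | Cc1cc(Br)ccc1O[Si](C)(C)C(C)(C)C | intermediate
4 | [4-bromo-2-(bromomethyl)phenoxy](tert-butyl)dimethylsilane | BrCc1cc(Br)ccc1O[Si](C)(C)C(C)(C)C | intermediate
5 | 2-bromo-3-methylcyclopent-2-en-1-one | CC1=C(Br)C(=O)CC1 | starting material
6 | {[5-bromo-2-(tert-butyldimethylsilyloxy)phenyl]methyl}zinc bromide (not isolated) | Br[Zn]Cc1cc(Br)ccc1O[Si](C)(C)C(C)(C)C | intermediate
7 | 2-{[5-bromo-2-(tert-butyldimethylsilyloxy)phenyl]methyl}-3-methylcyclopent-2-en-1-one | CC1=C(Cc2cc(Br)ccc2O[Si](C)(C)C(C)(C)C)C(=O)CC1 | intermediate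
8 | pent-4-ynal | C#CCCC=O | starting material
9 | 2-bromopropene | C=C(C)Br | starting material
10 | triethyl{[(3S)-2-methylhept-1-en-6-yn-3-yl]oxy}silane | C=C(C)[C@@H](O[Si](CC)(CC)CC)CCC#C | intermediate
11 | allyl bromide (3-bromoprop-1-ene) | C=CCBr | starting material
12 | [(1E,5S)-2,6-dimethyl-5-(triethylsilyloxy)hepta-1,6-dien-1-yl]dimethylalane (not isolated) | C=C(C)[C@@H](O[Si](CC)(CC)CC)CC/C(C)=C/[Al](C)C | intermediate
13 | triethyl{[(3S,6E)-2,6-dimethyldeca-1,6,9-trien-3-yl]oxy}silane | C=C(C)[C@@H](O[Si](CC)(CC)CC)CC/C(C)=C/CC=C | intermediate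
14 | triethyl{[(3S)-2-methyl-5-[(2S,3S)-2-methyl-3-(prop-2-en-1-yl)oxiran-2-yl]pent-1-en-3-yl]oxy}silane | C=C(C)[C@@H](O[Si](CC)(CC)CC)CC[C@]1(C)O[C@H]1CC=C | intermediate
15 | (3S,6S,7R)-7-bromo-2,6-dimethyl-3-(triethylsilyloxy)deca-1,9-dien-6-ol | C=C(C)[C@@H](O[Si](CC)(CC)CC)CC[C@](C)(O)[C@H](Br)CC=C | intermediate
16 | (3S,6S,7R)-7-bromo-2,6-dimethyl-3,6-bis(triethylsilyloxy)deca-1,9-diene | C=C(C)[C@@H](O[Si](CC)(CC)CC)CC[C@](C)(O[Si](CC)(CC)CC)[C@H](Br)CC=C | intermediate
17 | [(4R,5S,8S)-4-bromo-5,9-dimethyl-5,8-bis(triethylsilyloxy)dec-9-en-1-yl]bis(3-methylbutan-2-yl)borane (not isolated) | C=C(C)[C@@H](O[Si](CC)(CC)CC)CC[C@](C)(O[Si](CC)(CC)CC)[C@H](Br)CCCB(C(C)C(C)C)C(C)C(C)C | intermediate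
18 | (4R,5S,8S)-4-bromo-5,9-dimethyl-5,8-bis(triethylsilyloxy)dec-9-enal | C=C(C)[C@@H](O[Si](CC)(CC)CC)CC[C@](C)(O[Si](CC)(CC)CC)[C@H](Br)CCC=O | intermediate
19 | [(4R,5S,8S)-4-bromo-5,9-dimethyl-5,8-bis(triethylsilyloxy)dec-9-en-1-ylidene]hydrazine | C=C(C)[C@@H](O[Si](CC)(CC)CC)CC[C@](C)(O[Si](CC)(CC)CC)[C@H](Br)CCC=NN | intermediate
20 | (4R,5S,8S)-4-bromo-1-diazo-5,9-dimethyl-5,8-bis(triethylsilyloxy)dec-9-ene (not isolated) | C=C(C)[C@@H](O[Si](CC)(CC)CC)CC[C@](C)(O[Si](CC)(CC)CC)[C@H](Br)CCC=[N+]=[N-] | intermediate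
21 | (2R)-2-[(3R,4S,7S)-3-bromo-4,8-dimethyl-4,7-bis(triethylsilyloxy)non-8-en-1-yl]-3-{[5-bromo-2-(tert-butyldimethylsilyloxy)phenyl]methyl}-4-methylcyclohex-3-en-1-one | C=C(C)[C@@H](O[Si](CC)(CC)CC)CC[C@](C)(O[Si](CC)(CC)CC)[C@H](Br)CC[C@H]2C(=O)CCC(C)=C2Cc2cc(Br)ccc2O[Si](C)(C)C(C)(C)C | intermediate
22 | (6R)-6-[(3R,4S,7S)-3-bromo-4,8-dimethyl-4,7-bis(triethylsilyloxy)non-8-en-1-yl]-5-{[5-bromo-2-(tert-butyldimethylsilyloxy)phenyl]methyl}-4-methylcyclohexa-1,4-dien-1-yl trifluoromethanesulfonate | C=C(C)[C@@H](O[Si](CC)(CC)CC)CC[C@](C)(O[Si](CC)(CC)CC)[C@H](Br)CC[C@H]2C(OS(=O)(=O)C(F)(F)F)=CCC(C)=C2Cc2cc(Br)ccc2O[Si](C)(C)C(C)(C)C | intermediate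
23 | tert-butyl(4-bromo-2-{[(6S)-6-[(3R,4S,7S)-3-bromo-4,8-dimethyl-4,7-bis(triethylsilyloxy)non-8-en-1-yl]-2,5-dimethylcyclohexa-1,4-dien-1-yl]methyl}phenoxy)dimethylsilane | C=C(C)[C@@H](O[Si](CC)(CC)CC)CC[C@](C)(O[Si](CC)(CC)CC)[C@H](Br)CC[C@H]2C(C)=CCC(C)=C2Cc2cc(Br)ccc2O[Si](C)(C)C(C)(C)C | intermediate
24 | (3S,6S,7R)-7-bromo-9-[(1S)-2-{[5-bromo-2-(tert-butyldimethylsilyloxy)phenyl]methyl}-3,6-dimethylcyclohexa-2,5-dien-1-yl]-2,6-dimethyl-6-(triethylsilyloxy)non-1-en-3-ol | C=C(C)[C@@H](O)CC[C@](C)(O[Si](CC)(CC)CC)[C@H](Br)CC[C@H]2C(C)=CCC(C)=C2Cc2cc(Br)ccc2O[Si](C)(C)C(C)(C)C | intermediate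
25 | (3S,6S,7R,10S)-macrolactone bis-silyl ether: 26 with the phenol as tert-butyldimethylsilyl ether and the C6 hydroxyl as triethylsilyl ether | C=C(C)[C@@H]1CC[C@](C)(O[Si](CC)(CC)CC)[C@H](Br)CC[C@H]2C(C)=CCC(C)=C2Cc2cc(ccc2O[Si](C)(C)C(C)(C)C)C(=O)O1 | intermediate
26 | CNP0186361.2: (3S,6S,7R,10S) 15-membered lactone between the C3 oxygen and the 4-hydroxybenzoate carbon; isopropenyl on C3; C6 tertiary alcohol; C7 bromide; 1,4-dimethylcyclohexa-1,4-diene joining C10 and the benzylic C16 | C=C(C)[C@@H]1CC[C@](C)(O)[C@H](Br)CC[C@H]2C(C)=CCC(C)=C2Cc2cc(ccc2O)C(=O)O1 | target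

## Step count and risk

Total step count: 17 (steps 1–4 cyclopentenone half, steps 5–11 chain half, step 12 union, steps 13–17 endgame).
Longest linear sequence: 13 steps (steps 5–17, from pent-4-ynal).

Three steps most likely to fail:

Step 12 (the proposed new ring expansion). Possible failures are migration of the CH2 instead of the alkenyl carbon, Lewis-acid decomposition of the unstabilised diazoalkane (1,2-hydride shift, azine), or weak catalyst control at C10. The fallback uses the established selenium-based one-carbon ring enlargement of ketones, which is known to proceed with alkenyl migration on enones. It sets out from aldehyde 18 and enone 7 and comes back at 21. Aldehyde 18 is treated with PhSeH and ZnCl2 to give the bis(phenylselanyl)acetal F1. n-BuLi in THF at −78 °C cleaves one C–Se bond to give the α-selenoalkyllithium F2, which adds 1,2 to 7 to give the β-hydroxy selenide F3. TlOEt in CHCl3 (dichlorocarbene, selenonium ylide, semipinacol shift) then gives 21 together with the C10 epimer of 21 F4. The two are diastereomers because of the chain stereocentres and are separated by chromatography; this fallback gives up catalyst control at C10.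

Step 13 (regioselective enol triflate). If the amide base removes the doubly activated C10–H, the dienyl triflate forms and C10 is lost. The fallback avoids enolate chemistry. It sets out from 21 and comes back at 23, bypassing 22. MeLi/CeCl3 in THF at −78 °C adds methyl to the ketone anti to the pseudoaxial side chain to give the tertiary carbinol F5, whose hydroxyl is cis to the side chain and therefore trans to the C10–H. Syn-elimination with the Burgess reagent in benzene at 50 °C can then only take a C12 hydrogen (or a methyl hydrogen, a minor exocyclic isomer to be separated), giving 23.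

Step 16 (carbonylative macrolactonisation). Possible failures are slow oxidative addition to the electron-rich aryl bromide, oligomeric esters, or ionisation of the product allylic ester by zerovalent palladium at 85 °C. The fallback separates carbonylation from ring closure. It sets out from 24 and comes back at 25. Hydroxycarbonylation (Pd(OAc)2, Xantphos, CO 1 atm, H2O, Et3N, 1,4-dioxane, 80 °C) gives the seco acid F6, which is cyclised at room temperature under Shiina conditions (2-methyl-6-nitrobenzoic anhydride, DMAP, toluene, high dilution) to 25.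

## Further compounds

F1 | step 12 | (4R,5S,8S)-4-bromo-5,9-dimethyl-1,1-bis(phenylselanyl)-5,8-bis(triethylsilyloxy)dec-9-ene | C=C(C)[C@@H](O[Si](CC)(CC)CC)CC[C@](C)(O[Si](CC)(CC)CC)[C@H](Br)CCC([Se]c1ccccc1)[Se]c1ccccc1
F2 | step 12 | [(4R,5S,8S)-4-bromo-5,9-dimethyl-1-(phenylselanyl)-5,8-bis(triethylsilyloxy)dec-9-en-1-yl]lithium | C=C(C)[C@@H](O[Si](CC)(CC)CC)CC[C@](C)(O[Si](CC)(CC)CC)[C@H](Br)CCC([Li])[Se]c1ccccc1
F3 | step 12 | 2-{[5-bromo-2-(tert-butyldimethylsilyloxy)phenyl]methyl}-1-[(4R,5S,8S)-4-bromo-5,9-dimethyl-1-(phenylselanyl)-5,8-bis(triethylsilyloxy)dec-9-en-1-yl]-3-methylcyclopent-2-en-1-ol (diastereomer mixture at the two new centres) | C=C(C)[C@@H](O[Si](CC)(CC)CC)CC[C@](C)(O[Si](CC)(CC)CC)[C@H](Br)CCC([Se]c1ccccc1)C1(O)CCC(C)=C1Cc1cc(Br)ccc1O[Si](C)(C)C(C)(C)C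
F4 | step 12 | (2S)-2-[(3R,4S,7S)-3-bromo-4,8-dimethyl-4,7-bis(triethylsilyloxy)non-8-en-1-yl]-3-{[5-bromo-2-(tert-butyldimethylsilyloxy)phenyl]methyl}-4-methylcyclohex-3-en-1-one (C10 epimer of 21) | C=C(C)[C@@H](O[Si](CC)(CC)CC)CC[C@](C)(O[Si](CC)(CC)CC)[C@H](Br)CC[C@@H]2C(=O)CCC(C)=C2Cc2cc(Br)ccc2O[Si](C)(C)C(C)(C)C
F5 | step 13 | tertiary carbinol from methyl addition to 21: 2-[(3R,4S,7S)-3-bromo-4,8-dimethyl-4,7-bis(triethylsilyloxy)non-8-en-1-yl]-3-{[5-bromo-2-(tert-butyldimethylsilyloxy)phenyl]methyl}-1,4-dimethylcyclohex-3-en-1-ol with the hydroxyl cis to the side chain | C=C(C)[C@@H](O[Si](CC)(CC)CC)CC[C@](C)(O[Si](CC)(CC)CC)[C@H](Br)CC[C@H]2[C@@](C)(O)CCC(C)=C2Cc2cc(Br)ccc2O[Si](C)(C)C(C)(C)C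
F6 | step 16 | seco acid: 3-{[(6S)-6-[(3R,4S,7S)-3-bromo-7-hydroxy-4,8-dimethyl-4-(triethylsilyloxy)non-8-en-1-yl]-2,5-dimethylcyclohexa-1,4-dien-1-yl]methyl}-4-(tert-butyldimethylsilyloxy)benzoic acid | C=C(C)[C@@H](O)CC[C@](C)(O[Si](CC)(CC)CC)[C@H](Br)CC[C@H]2C(C)=CCC(C)=C2Cc2cc(ccc2O[Si](C)(C)C(C)(C)C)C(=O)O
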